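## Structural features

The target is a furanoheliangolide built on a ten-membered carbocycle C1–C10. An oxygen bridge from C10 to C3 turns C1(=O)–C2=C3–O–C10 into a 3(2H)-furanone, and C6/C7 are fused to an α-methylene-γ-butyrolactone (C11, C12, C13; ring oxygen on C6). The C4=C5 bond is trisubstituted, Z, and conjugated to the furanone. Five stereocentres stand in a row (6R,7S,8S,9R,10R): the lactone is trans-fused (H6 and H7 anti), C8 and C9 carry a threo diol with unlike esters (isovalerate on O8, acetate on O9), and C10 is a quaternary carbinol carbon bearing methyl C14. The fragile groups are the exo-methylene lactone (a Michael acceptor, opened by base), the two neighbouring secondary esters (hydrolysis, acyl migration), the allylic C6–O bond and the vinylogous ester of the furanone. The real difficulty is twofold: closing a strained, bridged ten-membered ring that holds a cis alkene, and building the contiguous C6–C10 array with a quaternary C10 beside a differentiated diol. The key step exploits the fact that the ring O–C3=C2–C1(=O)–C10 is the dehydrated hemiketal of a C1,C3-diketone and the C10 hydroxyl. C3 can therefore begin as the carbonyl of an ester on O10 inside a nine-membered lactone (O10, C3 to C10), and one C2–C3 bond converts that lactone into both the carbocycle and the furanone.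

## Logic of the disconnections

31 to 29: the two ester C–O bonds on O8 and O9 are cut. Both acyl groups are base- and nucleophile-labile, so they are put on last. The gain is a free diol on a finished skeleton. The demand is that the first acyl group goes to O8 (next to methine C7) and not to O9 (next to quaternary C10).

29 to 28 to 26 to 25: the ketal C–O bonds, the lactone C12–O6 bond (with C12 taken down to the alcohol level) and two O–Si bonds are cut. This removes the electrophilic methylene lactone from the enolate chemistry. The ketal is kept until the lactone exists, so that only O6, not O8, can close on C12. The demand is an oxidation that picks the primary allylic alcohol.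

25 to 22: the C2–C3 bond is cut and the furanone oxygen bridge is reopened to an ester on O10. A ten-membered carbocycle becomes a nine-membered lactone, and the C–C bond is made through a five-membered transition state. The demand on 22 is a single enolisable ketone and a single ester.

22 to 21: the C4=C5 bond is cut (ring-closing metathesis). This gives an acyclic ester whose alkene geometry need not be controlled, because the nine-membered ring only tolerates the cis enoate. The demand is closure of a medium ring onto a 1,1-disubstituted acrylate.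

21 to 17 and 18: the ester bond C3–O10 and the C1–C10 bond are cut. The acetyl group comes from an acyl-anion equivalent added to a methyl ketone, and the resulting tertiary alkoxide is acylated directly by 18. The demand is Felkin–Anh face selectivity at C10 and acylation of a hindered alkoxide.

17 to 13: the C10–C14 bond is cut and C10 is taken back to a protected primary alcohol. This keeps the C10 terminus inert while C6, C7 and C12 are built. The demand is a protecting group removable beside two silyl ethers.

13 to 11 to 9: two O–Si bonds, the C12 oxidation level and the lactone C12–O6 bond are traced back. An allylation through the usual (Z)-2-(bromomethyl)enoate can only give the 6,7-syn adduct, which corresponds to a cis lactone. The lactone C–O bond is therefore formed by carboxylate displacement at C6 with inversion. The demand is clean inversion at an allylic carbinol.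

9 to 7 and 8: the C6–C7 bond is cut (Barbier allylation at the γ-carbon). Three carbons of 8 and the whole lactone unit are joined in one step. The demand is attack on the correct face of C7 under the influence of C8.

7 to 4 and 5: the C7–C11 bond is cut (Morita–Baylis–Hillman reaction followed by allylic transposition to the bromide). The gain is an aldehyde and a commodity acrylate.

4 to 1: no skeletal bond is cut. The C2-symmetric 1 supplies C8 and C9 with both oxygens and the correct threo relationship, and its two termini become C7 and C10. The demand is a mono-functionalisation of a symmetric diol.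

## Other disconnections considered

Alternative 1: The cut is at the C9–O and C10–O bonds, so both oxygens and both configurations would come from an arene. The forward key step is the whole-cell cis-dihydroxylation of benzoic acid A1 by benzoate 1,2-dioxygenase at the ipso and ortho carbons, giving the cis-diol acid A2 as one enantiomer; no ring of the target is closed.
- In its favour: an absolute, reagent-independent configuration at the quaternary carbinol C10 and at C9 from an achiral feedstock. On C10 stereocontrol this is the better plan, because the chosen route relies on substrate-controlled addition to a ketone.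
- Against it: a CIP comparison shows that A2 fits the target only if its carboxyl group becomes methyl C14, its C2 becomes C9, C3 and C4 become C8 and C7, and C6 becomes the C1 ketone after cleavage of the C5=C6 bond. The opposite assignment (carboxyl as C1) would give the wrong C10. The carboxyl group must therefore be reduced to a methyl group, the diene must receive an oxygen at C8 and a carbon branch at C7 with control, and the ring must be cleaved.
- Comparison: it delivers two stereocentres, as 1 does (equal on that count), but in a less convenient oxidation pattern. It offers no ring-forming event, so it would still need the acyl-transfer closure or one of the other two ideas. It is clearly longer in steps.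

Alternative 2: The cuts are C2–C3 and C3–C4, with C3 delivered by carbonylation. In the forward step zerovalent palladium inserts into the Z C4–I bond of the open-chain iodoalkyne A3, the acylpalladium formed by carbonyl insertion is captured by the copper acetylide of C2, and reductive elimination closes the ten-membered ynone A4. A 1,3-transposition (amine conjugate addition at C1 and closure of the C10 hydroxyl on C3, or a gold-catalysed hydration and cyclisation) would then give the furanone.
- In its favour: it is the most convergent plan, both esters and the lactone are already in place in A3, and there is no protecting-group endgame. After the key step it is better in step economy than the chosen route, which needs five further steps.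
- Against it: the ring must hold a linear C–C≡C–C unit together with a cis alkene and a trans-fused lactone, so the closure is strained and entropically costly. Oligomerisation and direct non-carbonylative coupling to a nine-membered enyne compete. Zerovalent palladium can ionise the allylic C6–O lactone bond or engage the exo-methylene lactone. The later amine step meets a Michael-acceptor lactone.
- Comparison: both plans form C2–C3 last and use the C10 hydroxyl for the furanone (equal in logic). The chosen plan replaces a macrocyclisation by a five-membered closure and keeps the sensitive lactone and esters out of the ring-forming step.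

Alternative 3: The cut is the C8–C9 bond. In the forward step a ruthenium alkylidene joins the vinyl group on C10 of a preformed furanone and the vinyl group on C7 of a preformed lactone in diene A5, giving the tricycle A6 with an E C8=C9 bond. A syn dihydroxylation would then install O8 and O9.
- In its favour: both metathesis partners are monosubstituted alkenes, which is better than the methacrylate of the chosen route. Furanone and lactone are made on small fragments, and an E alkene plus a syn addition does give the required threo diol.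
- Against it: E geometry is not assured in a bridged ten-membered ring, and a Z alkene would lead to the erythro diol. The dihydroxylation must select C8=C9 among four alkenes and the correct face, with only the ring conformation to direct it. C7 and a vinyl-bearing quaternary C10 must be made separately.
- Comparison: the two hydroxyls still need differentiation, which is equal to the chosen plan. The chosen plan imports C8 and C9 from the chiral pool with certainty, while this alternative creates them last and without a control element. In step count the alternative could be equal or slightly better if every selectivity held.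

Key step: step 17

Remark: germacranolide numbering is used for every intermediate (C1 ketone, C3 furanone enol-ether carbon, C6 lactone carbinol, C10 quaternary carbinol, C12 lactone carbonyl, C13 exo-methylene, C14/C15 methyls). The target was read as 4Z,6R,7S,8S,9R,10R, and 22 and 25 were checked atom by atom against 31 and are drawn to that assignment (TBS = tert-butyldimethylsilyl, PMB = 4-methoxybenzyl).

## Route

Step 1
Reactants: 1 dimethyl (4R,5R)-2,2-dimethyl-1,3-dioxolane-4,5-dicarboxylate (dimethyl 2,3-O-isopropylidene-L-tartrate)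
Product: 2 [(4S,5S)-2,2-dimethyl-1,3-dioxolane-4,5-diyl]dimethanol
Conditions: LiAlH4, THF, 0 °C → rt
Reagents that add atoms: none
Why: Hydride reduction of both esters (LiAlH4 ester reduction); the two stereocentres, the future C8 and C9, are not touched, and the change of descriptor is only a priority effect.

Step 2
Reactants: 2 [(4S,5S)-2,2-dimethyl-1,3-dioxolane-4,5-diyl]dimethanol
Product: 3 [(4S,5S)-5-{[(4-methoxybenzyl)oxy]methyl}-2,2-dimethyl-1,3-dioxolan-4-yl]methanol
Conditions: NaH (1.0 equiv), 4-MeOC6H4CH2Cl (1.0 equiv), n-Bu4NI (cat.), THF/DMF, 0 °C → rt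
Reagents that add atoms: 4-methoxybenzyl chloride, COc1ccc(CCl)cc1
Why: Williamson etherification; the diol is C2-symmetric, so either hydroxyl gives the same mono-ether and one equivalent of base limits the reaction to one oxygen, which marks the future C10 terminus.

Step 3
Reactants: 3 [(4S,5S)-5-{[(4-methoxybenzyl)oxy]methyl}-2,2-dimethyl-1,3-dioxolan-4-yl]methanol
Product: 4 (4R,5S)-5-{[(4-methoxybenzyl)oxy]methyl}-2,2-dimethyl-1,3-dioxolane-4-carbaldehyde
Conditions: Dess–Martin periodinane, CH2Cl2, 0 °C → rt
Reagents that add atoms: none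
Why: Dess–Martin oxidation of the primary alcohol to the C7 aldehyde; the trans-dioxolane is the thermodynamically preferred arrangement, so the α-stereocentre C8 should not be lost by enolisation.

Step 4
Reactants: 4 (4R,5S)-5-{[(4-methoxybenzyl)oxy]methyl}-2,2-dimethyl-1,3-dioxolane-4-carbaldehyde; 5 methyl acrylate
Product: 6 methyl 2-{hydroxy[(4S,5S)-5-{[(4-methoxybenzyl)oxy]methyl}-2,2-dimethyl-1,3-dioxolan-4-yl]methyl}prop-2-enoate (both C7 epimers)
Conditions: DABCO (1 equiv), 5 (5 equiv), MeOH, rt
Reagents that add atoms: none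
Why: Morita–Baylis–Hillman reaction forms the C7–C11 bond; the new carbinol centre may form as a mixture because C7 becomes sp2 in step 5.

Step 5
Reactants: 6 methyl 2-{hydroxy[(4S,5S)-5-{[(4-methoxybenzyl)oxy]methyl}-2,2-dimethyl-1,3-dioxolan-4-yl]methyl}prop-2-enoate
Product: 7 methyl (2Z)-2-(bromomethyl)-3-[(4S,5S)-5-{[(4-methoxybenzyl)oxy]methyl}-2,2-dimethyl-1,3-dioxolan-4-yl]prop-2-enoate
Conditions: N-bromosuccinimide, Me2S, CH2Cl2, 0 °C → rt
Reagents that add atoms: N-bromosuccinimide, O=C1CCC(=O)N1Br
Why: Corey–Kim-type activation of the alcohol and SN2′ delivery of bromide (allylic transposition); acrylate-derived adducts should give the enoate with the C8 substituent trans to the ester and cis to CH2Br (2Z).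

Step 6
Reactants: 7 methyl (2Z)-2-(bromomethyl)-3-[(4S,5S)-5-{[(4-methoxybenzyl)oxy]methyl}-2,2-dimethyl-1,3-dioxolan-4-yl]prop-2-enoate; 8 acrolein
Product: 9 methyl (3S,4S)-4-hydroxy-3-[(4S,5S)-5-{[(4-methoxybenzyl)oxy]methyl}-2,2-dimethyl-1,3-dioxolan-4-yl]-2-methylidenehex-5-enoate (6S,7S in germacranolide numbering)
Conditions: In powder (1.5 equiv), 8 (3 equiv), THF/H2O (1:1), rt
Reagents that add atoms: none
Why: Barbier-type 2-(alkoxycarbonyl)allylation: the allylindium species adds through its γ-carbon C7 to the aldehyde in a chair Zimmerman–Traxler transition state, and the Z-type allyl unit puts C8 axial so that the 6,7-syn adduct (6S) should form. Allylic 1,3-strain against the CH2–In group holds H8 in the alkene plane, so the aldehyde should add to C7 on the face away from C9, which gives the C7 configuration of the target; the 6S centre is the wrong one for a trans lactone and is inverted in step 8.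

Step 7
Reactants: 9 methyl (3S,4S)-4-hydroxy-3-[(4S,5S)-5-{[(4-methoxybenzyl)oxy]methyl}-2,2-dimethyl-1,3-dioxolan-4-yl]-2-methylidenehex-5-enoate
Product: 10 (3S,4S)-4-hydroxy-3-[(4S,5S)-5-{[(4-methoxybenzyl)oxy]methyl}-2,2-dimethyl-1,3-dioxolan-4-yl]-2-methylidenehex-5-enoic acid
Conditions: LiOH·H2O (2 equiv), THF/H2O (3:1), 0 °C; then cold 0.5 M HCl to pH 4
Reagents that add atoms: lithium hydroxide, [Li+].[OH-]
Why: Ester saponification, which would also reopen any cis lactone formed in step 6; the hydroxy acid is extracted cold and used at once so that it does not lactonise with retention.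

Step 8
Reactants: 10 (3S,4S)-4-hydroxy-3-[(4S,5S)-5-{[(4-methoxybenzyl)oxy]methyl}-2,2-dimethyl-1,3-dioxolan-4-yl]-2-methylidenehex-5-enoic acid
Product: 11 (4S,5R)-5-ethenyl-4-[(4S,5S)-5-{[(4-methoxybenzyl)oxy]methyl}-2,2-dimethyl-1,3-dioxolan-4-yl]-3-methylideneoxolan-2-one (trans lactone, 6R,7S)
Conditions: PPh3, diisopropyl azodicarboxylate, THF (0.01 M), 0 °C
Reagents that add atoms: none
Why: Mitsunobu lactonisation: the C6 hydroxyl is activated as its alkoxyphosphonium ion and displaced by the carboxylate in a 5-exo-tet SN2 closure, so C6 should invert from S to R and the trans-fused α-methylene lactone of the target results. An SN2′ closure would need a seven-membered ring and should not compete.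

Step 9
Reactants: 11 (4S,5R)-5-ethenyl-4-[(4S,5S)-5-{[(4-methoxybenzyl)oxy]methyl}-2,2-dimethyl-1,3-dioxolan-4-yl]-3-methylideneoxolan-2-one
Product: 12 (3S,4R)-3-[(4S,5S)-5-{[(4-methoxybenzyl)oxy]methyl}-2,2-dimethyl-1,3-dioxolan-4-yl]-2-methylidenehex-5-ene-1,4-diol
Conditions: i-Bu2AlH (4 equiv), CH2Cl2, −78 → 0 °C
Reagents that add atoms: none
Why: 1,2-Reduction of the lactone through the lactol to the 2-methylene-1,4-diol (i-Bu2AlH lactone reduction); the aluminium hydride should not reduce the exo-methylene group in a conjugate sense, and no stereocentre is touched.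

Step 10
Reactants: 12 (3S,4R)-3-[(4S,5S)-5-{[(4-methoxybenzyl)oxy]methyl}-2,2-dimethyl-1,3-dioxolan-4-yl]-2-methylidenehex-5-ene-1,4-diol
Product: 13 (4S,5S)-4-[(3R,4R)-4-(TBS-oxy)-2-(TBS-oxymethyl)hexa-1,5-dien-3-yl]-5-{[(4-methoxybenzyl)oxy]methyl}-2,2-dimethyl-1,3-dioxolane
Conditions: t-BuMe2SiOSO2CF3 (2.5 equiv), 2,6-lutidine, CH2Cl2, −78 → 0 °C
Reagents that add atoms: tert-butyldimethylsilyl trifluoromethanesulfonate, CC(C)(C)[Si](C)(C)OS(=O)(=O)C(F)(F)F
Why: Silylation of both hydroxyls with the silyl triflate, which is needed for the hindered secondary C6 hydroxyl; the change of the C7 descriptor to R is a priority effect only.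

Step 11
Reactants: 13 (4S,5S)-4-[(3R,4R)-4-(TBS-oxy)-2-(TBS-oxymethyl)hexa-1,5-dien-3-yl]-5-{[(4-methoxybenzyl)oxy]methyl}-2,2-dimethyl-1,3-dioxolane
Product: 14 [(4S,5S)-5-[(3R,4R)-4-(TBS-oxy)-2-(TBS-oxymethyl)hexa-1,5-dien-3-yl]-2,2-dimethyl-1,3-dioxolan-4-yl]methanol
Conditions: DDQ, CH2Cl2/pH 7 phosphate buffer (10:1), 0 °C
Reagents that add atoms: none
Why: Oxidative cleavage of the PMB ether (electron-transfer oxidation of the electron-rich arene); silyl ethers, ketal and the isolated alkenes should be inert.

Step 12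
Reactants: 14 [(4S,5S)-5-[(3R,4R)-4-(TBS-oxy)-2-(TBS-oxymethyl)hexa-1,5-dien-3-yl]-2,2-dimethyl-1,3-dioxolan-4-yl]methanol
Product: 15 (4R,5S)-5-[(3R,4R)-4-(TBS-oxy)-2-(TBS-oxymethyl)hexa-1,5-dien-3-yl]-2,2-dimethyl-1,3-dioxolane-4-carbaldehyde
Conditions: Dess–Martin periodinane, CH2Cl2, 0 °C → rt
Reagents that add atoms: none
Why: Dess–Martin oxidation to the C10 aldehyde; as in step 3 the trans-dioxolane protects C9 against epimerisation.

Step 13
Reactants: 15 (4R,5S)-5-[(3R,4R)-4-(TBS-oxy)-2-(TBS-oxymethyl)hexa-1,5-dien-3-yl]-2,2-dimethyl-1,3-dioxolane-4-carbaldehyde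
Product: 16 1-[(4S,5S)-5-[(3R,4R)-4-(TBS-oxy)-2-(TBS-oxymethyl)hexa-1,5-dien-3-yl]-2,2-dimethyl-1,3-dioxolan-4-yl]ethan-1-ol (both C10 epimers)
Conditions: MeMgBr, THF, −78 °C
Reagents that add atoms: methylmagnesium bromide, C[Mg]Br
Why: Grignard addition brings in C14; the carbinol configuration is irrelevant because it is oxidised in step 14.

Step 14
Reactants: 16 1-[(4S,5S)-5-[(3R,4R)-4-(TBS-oxy)-2-(TBS-oxymethyl)hexa-1,5-dien-3-yl]-2,2-dimethyl-1,3-dioxolan-4-yl]ethan-1-ol
Product: 17 1-[(4R,5S)-5-[(3R,4R)-4-(TBS-oxy)-2-(TBS-oxymethyl)hexa-1,5-dien-3-yl]-2,2-dimethyl-1,3-dioxolan-4-yl]ethan-1-one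
Conditions: Dess–Martin periodinane, CH2Cl2, 0 °C → rt
Reagents that add atoms: none
Why: Dess–Martin oxidation of the secondary alcohol to the C10 methyl ketone.

Step 15
Reactants: 17 1-[(4R,5S)-5-[(3R,4R)-4-(TBS-oxy)-2-(TBS-oxymethyl)hexa-1,5-dien-3-yl]-2,2-dimethyl-1,3-dioxolan-4-yl]ethan-1-one; 18 methacryloyl chloride
Product: 21 (2R)-2-[(4R,5S)-5-[(3R,4R)-4-(TBS-oxy)-2-(TBS-oxymethyl)hexa-1,5-dien-3-yl]-2,2-dimethyl-1,3-dioxolan-4-yl]-3-oxobutan-2-yl 2-methylprop-2-enoate, via lithium alkoxide 19 (not isolated), via enol ether methacrylate 20 (not isolated)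
Conditions: CH2=C(OEt)Li (1.3 equiv, from ethyl vinyl ether and t-BuLi, THF, −78 → 0 °C), THF, −78 °C; then 18 (3 equiv), −78 → 0 °C; then 0.5 M HCl, THF, 0 °C
Reagents that add atoms: 1-ethoxyvinyllithium, [Li]C(=C)OCC; water, O
Why: 1,2-Addition of an acyl-anion equivalent to the ketone under Felkin–Anh control: with lithium in THF the dioxolane oxygen is a poor chelator, the C9–O bond stands anti to the incoming carbon and the nucleophile passes H9, which should set C10 as R. The tertiary lithium alkoxide is O-acylated in the same flask by 18 (ester formation), and brief dilute acid hydrolyses the enol ether to the acetyl group without touching silyl ethers or ketal.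

Step 16
Reactants: 21 (2R)-2-[(4R,5S)-5-[(3R,4R)-4-(TBS-oxy)-2-(TBS-oxymethyl)hexa-1,5-dien-3-yl]-2,2-dimethyl-1,3-dioxolan-4-yl]-3-oxobutan-2-yl 2-methylprop-2-enoate
Product: 22 (4Z,6R,7R,8S,9R,10R) nine-membered lactone: ring O10–C3(=O)–C4(CH3)=C5–C6(OTBS)–C7[C(=CH2)CH2OTBS]–C8–C9–C10(CH3)(COCH3) with O8/O9 as isopropylidene ketal
Conditions: second-generation Hoveyda–Grubbs catalyst RuCl2(=CH-C6H4-2-O-i-Pr)(H2IMes) (15 mol %), 1,4-benzoquinone (30 mol %), toluene (1 mM), 80 °C
Reagents that add atoms: none
Why: Ring-closing metathesis: the ruthenium carbene should load on the monosubstituted C5 vinyl group and close onto the methacrylate, and a nine-membered ring can only hold the cis (Z) enoate. The trans ketal and the quaternary C10 restrict the chain and favour cyclisation, and the C11=C13 alkene is a spectator because it could only give a cyclobutene.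

Step 17
Reactants: 22 (4Z,6R,7R,8S,9R,10R) nine-membered lactone with C10 acetyl, C6 OTBS, C7 C(=CH2)CH2OTBS and O8/O9 isopropylidene ketal
Product: 25 (4Z,6R,7R,8S,9R,10R)-6-(TBS-oxy)-7-[3-(TBS-oxy)prop-1-en-2-yl]-8,9-(isopropylidenedioxy)-4,10-dimethyl-3,10-epoxycyclodeca-2,4-dien-1-one, via lithium enolate 23 (not isolated), via ring-expanded hydroxy diketone 24 (not isolated)
Conditions: LiN(SiMe3)2 (2.2 equiv), THF, −78 → −20 °C; AcOH; then p-TsOH·H2O (0.2 equiv), CH2Cl2, 4 Å molecular sieves, rt
Reagents that add atoms: none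
Why: LiN(SiMe3)2 removes a proton from the C2 methyl group, the only enolisable position of the ketone because C10 is quaternary, and the enolate carbon adds to the lactone carbonyl C3 three atoms away in a 5-exo-trig closure. This is an intramolecular Claisen condensation of the Baker–Venkataraman type, the known base-induced conversion of tertiary α-acyloxy ketones into 3(2H)-furanones. Collapse of the tetrahedral intermediate breaks the C3–O10 bond, so the nine-membered lactone becomes the ten-membered carbocycle by ring expansion and not by macrocyclisation, and the second equivalent of base holds the 1,3-diketone as its enolate, which should make the transfer irreversible. Acid then lets the C10 hydroxyl add back to the C3 carbonyl (5-exo-trig hemiketal formation) and dehydrate to the conjugated furanone, which closes the oxygen bridge. No stereocentre is formed, and C6 to C10 carry no hydrogen acidic enough to be disturbed. The step needs site selectivity for the ketone methyl group over the γ-hydrogen at C6 of the enoate, which the large acidity difference secures, and it needs a single acyl acceptor, which is secured because O6 and O12 are silyl ethers and O8/O9 a ketal. O-acyl transfer to the enolate oxygen is reversible and should drain into the diketone enolate. The Z geometry of C4=C5 is fixed by the ring of 22 and is carried into 25.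

Step 18
Reactants: 25 (4Z,6R,7R,8S,9R,10R)-6-(TBS-oxy)-7-[3-(TBS-oxy)prop-1-en-2-yl]-8,9-(isopropylidenedioxy)-4,10-dimethyl-3,10-epoxycyclodeca-2,4-dien-1-one
Product: 26 (4Z,6R,7S,8S,9R,10R)-6-hydroxy-7-(3-hydroxyprop-1-en-2-yl)-8,9-(isopropylidenedioxy)-4,10-dimethyl-3,10-epoxycyclodeca-2,4-dien-1-one
Conditions: HF·pyridine, pyridine, THF, 0 °C → rt
Reagents that add atoms: none
Why: Fluoride-mediated desilylation of both ethers under buffered, non-basic conditions that spare the ketal and the furanone; the descriptor at C7 changes by priority only.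

Step 19
Reactants: 26 (4Z,6R,7S,8S,9R,10R)-6-hydroxy-7-(3-hydroxyprop-1-en-2-yl)-8,9-(isopropylidenedioxy)-4,10-dimethyl-3,10-epoxycyclodeca-2,4-dien-1-one
Product: 28 (4Z,6R,7S,8S,9R,10R)-8,9-(isopropylidenedioxy)-1-oxo-3,10-epoxygermacra-2,4,11(13)-trien-12,6-olide, via lactol 27 (not isolated)
Conditions: TEMPO (0.2 equiv), PhI(OAc)2 (2.5 equiv), CH2Cl2, rt
Reagents that add atoms: none
Why: Oxoammonium (TEMPO) oxidation is selective for the primary allylic alcohol; the enal is trapped by the C6 hydroxyl as a lactol, which is oxidised on to the α-methylene lactone (oxidative lactonisation of a 1,4-diol). O8 is still tied up in the ketal, so only the 12,6-olide can form.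

Step 20
Reactants: 28 (4Z,6R,7S,8S,9R,10R)-8,9-(isopropylidenedioxy)-1-oxo-3,10-epoxygermacra-2,4,11(13)-trien-12,6-olide
Product: 29 (4Z,6R,7R,8S,9R,10R)-8,9-dihydroxy-1-oxo-3,10-epoxygermacra-2,4,11(13)-trien-12,6-olide
Conditions: CF3CO2H/H2O/CH2Cl2 (5:1:10), 0 °C
Reagents that add atoms: none
Why: Acid-catalysed ketal hydrolysis; the trans-fused dioxolane on the medium ring is strained and should open readily, while the lactone and the vinylogous ester are stable to aqueous acid.

Step 21
Reactants: 29 (4Z,6R,7R,8S,9R,10R)-8,9-dihydroxy-1-oxo-3,10-epoxygermacra-2,4,11(13)-trien-12,6-olide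
Product: 30 (4Z,6R,7S,8S,9R,10R)-9-hydroxy-8-(3-methylbutanoyloxy)-1-oxo-3,10-epoxygermacra-2,4,11(13)-trien-12,6-olide
Conditions: (i-PrCH2CO)2O (1.1 equiv), DMAP (0.1 equiv), 2,4,6-collidine, CH2Cl2, −20 → 0 °C
Reagents that add atoms: 3-methylbutanoic anhydride, CC(C)CC(=O)OC(=O)CC(C)C
Why: DMAP-catalysed acylation under kinetic control; O8 sits next to the methine C7, whereas O9 is neopentyl-like beside the quaternary C10, so the first acyl group should go to O8.

Step 22
Reactants: 30 (4Z,6R,7S,8S,9R,10R)-9-hydroxy-8-(3-methylbutanoyloxy)-1-oxo-3,10-epoxygermacra-2,4,11(13)-trien-12,6-olide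
Product: 31 (4Z,6R,7S,8S,9R,10R)-9-acetoxy-8-(3-methylbutanoyloxy)-1-oxo-3,10-epoxygermacra-2,4,11(13)-trien-12,6-olide (CNP0255553.1)
Conditions: Ac2O, DMAP, pyridine, CH2Cl2, rt
Reagents that add atoms: acetic anhydride, CC(=O)OC(C)=O
Why: DMAP-catalysed acetylation of the remaining hindered secondary hydroxyl; the small acetyl donor in excess should reach O9 without base strong enough to open the lactone or move the isovalerate.

## Compound list

1 | dimethyl (4R,5R)-2,2-dimethyl-1,3-dioxolane-4,5-dicarboxylate | COC(=O)[C@@H]1OC(C)(C)O[C@H]1C(=O)OC | starting material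
2 | [(4S,5S)-2,2-dimethyl-1,3-dioxolane-4,5-diyl]dimethanol | OC[C@@H]1OC(C)(C)O[C@H]1CO | intermediate
3 | [(4S,5S)-5-{[(4-methoxybenzyl)oxy]methyl}-2,2-dimethyl-1,3-dioxolan-4-yl]methanol | COc1ccc(COC[C@@H]2OC(C)(C)O[C@H]2CO)cc1 | intermediate
4 | (4R,5S)-5-{[(4-methoxybenzyl)oxy]methyl}-2,2-dimethyl-1,3-dioxolane-4-carbaldehyde | COc1ccc(COC[C@@H]2OC(C)(C)O[C@H]2C=O)cc1 | intermediate
5 | methyl acrylate | C=CC(=O)OC | starting material
6 | methyl 2-{hydroxy[(4S,5S)-5-{[(4-methoxybenzyl)oxy]methyl}-2,2-dimethyl-1,3-dioxolan-4-yl]methyl}prop-2-enoate (both C7 epimers) | COc1ccc(COC[C@@H]2OC(C)(C)O[C@H]2C(O)C(=C)C(=O)OC)cc1 | intermediate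
7 | methyl (2Z)-2-(bromomethyl)-3-[(4S,5S)-5-{[(4-methoxybenzyl)oxy]methyl}-2,2-dimethyl-1,3-dioxolan-4-yl]prop-2-enoate | COc1ccc(COC[C@@H]2OC(C)(C)O[C@H]2/C=C(\CBr)C(=O)OC)cc1 | intermediate
8 | acrolein | C=CC=O | starting material
9 | methyl (3S,4S)-4-hydroxy-3-[(4S,5S)-5-{[(4-methoxybenzyl)oxy]methyl}-2,2-dimethyl-1,3-dioxolan-4-yl]-2-methylidenehex-5-enoate | COc1ccc(COC[C@@H]2OC(C)(C)O[C@H]2[C@H]([C@@H](O)C=C)C(=C)C(=O)OC)cc1 | intermediate
10 | (3S,4S)-4-hydroxy-3-[(4S,5S)-5-{[(4-methoxybenzyl)oxy]methyl}-2,2-dimethyl-1,3-dioxolan-4-yl]-2-methylidenehex-5-enoic acid | COc1ccc(COC[C@@H]2OC(C)(C)O[C@H]2[C@H]([C@@H](O)C=C)C(=C)C(=O)O)cc1 | intermediate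
11 | (4S,5R)-5-ethenyl-4-[(4S,5S)-5-{[(4-methoxybenzyl)oxy]methyl}-2,2-dimethyl-1,3-dioxolan-4-yl]-3-methylideneoxolan-2-one | C=C1C(=O)O[C@H](C=C)[C@H]1[C@@H]2OC(C)(C)O[C@H]2COCc3ccc(OC)cc3 | intermediate
12 | (3S,4R)-3-[(4S,5S)-5-{[(4-methoxybenzyl)oxy]methyl}-2,2-dimethyl-1,3-dioxolan-4-yl]-2-methylidenehex-5-ene-1,4-diol | COc1ccc(COC[C@@H]2OC(C)(C)O[C@H]2[C@H]([C@H](O)C=C)C(=C)CO)cc1 | intermediate
13 | (4S,5S)-4-[(3R,4R)-4-(TBS-oxy)-2-(TBS-oxymethyl)hexa-1,5-dien-3-yl]-5-{[(4-methoxybenzyl)oxy]methyl}-2,2-dimethyl-1,3-dioxolane | COc1ccc(COC[C@@H]2OC(C)(C)O[C@H]2[C@H]([C@H](O[Si](C)(C)C(C)(C)C)C=C)C(=C)CO[Si](C)(C)C(C)(C)C)cc1 | intermediate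
14 | [(4S,5S)-5-[(3R,4R)-4-(TBS-oxy)-2-(TBS-oxymethyl)hexa-1,5-dien-3-yl]-2,2-dimethyl-1,3-dioxolan-4-yl]methanol | OC[C@@H]1OC(C)(C)O[C@H]1[C@H]([C@H](O[Si](C)(C)C(C)(C)C)C=C)C(=C)CO[Si](C)(C)C(C)(C)C | intermediate
15 | (4R,5S)-5-[(3R,4R)-4-(TBS-oxy)-2-(TBS-oxymethyl)hexa-1,5-dien-3-yl]-2,2-dimethyl-1,3-dioxolane-4-carbaldehyde | O=C[C@@H]1OC(C)(C)O[C@H]1[C@H]([C@H](O[Si](C)(C)C(C)(C)C)C=C)C(=C)CO[Si](C)(C)C(C)(C)C | intermediate
16 | 1-[(4S,5S)-5-[(3R,4R)-4-(TBS-oxy)-2-(TBS-oxymethyl)hexa-1,5-dien-3-yl]-2,2-dimethyl-1,3-dioxolan-4-yl]ethan-1-ol (both C10 epimers) | CC(O)[C@@H]1OC(C)(C)O[C@H]1[C@H]([C@H](O[Si](C)(C)C(C)(C)C)C=C)C(=C)CO[Si](C)(C)C(C)(C)C | intermediate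
17 | 1-[(4R,5S)-5-[(3R,4R)-4-(TBS-oxy)-2-(TBS-oxymethyl)hexa-1,5-dien-3-yl]-2,2-dimethyl-1,3-dioxolan-4-yl]ethan-1-one | CC(=O)[C@@H]1OC(C)(C)O[C@H]1[C@H]([C@H](O[Si](C)(C)C(C)(C)C)C=C)C(=C)CO[Si](C)(C)C(C)(C)C | intermediate
18 | methacryloyl chloride | C=C(C)C(=O)Cl | starting material
19 | lithium (2R)-3-ethoxy-2-[(4R,5S)-5-[(3R,4R)-4-(TBS-oxy)-2-(TBS-oxymethyl)hexa-1,5-dien-3-yl]-2,2-dimethyl-1,3-dioxolan-4-yl]but-3-en-2-olate (not isolated) | [Li+].C=C(OCC)[C@](C)([O-])[C@@H]1OC(C)(C)O[C@H]1[C@H]([C@H](O[Si](C)(C)C(C)(C)C)C=C)C(=C)CO[Si](C)(C)C(C)(C)C | intermediate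
20 | (2R)-3-ethoxy-2-[(4R,5S)-5-[(3R,4R)-4-(TBS-oxy)-2-(TBS-oxymethyl)hexa-1,5-dien-3-yl]-2,2-dimethyl-1,3-dioxolan-4-yl]but-3-en-2-yl 2-methylprop-2-enoate (not isolated) | C=C(OCC)[C@](C)(OC(=O)C(C)=C)[C@@H]1OC(C)(C)O[C@H]1[C@H]([C@H](O[Si](C)(C)C(C)(C)C)C=C)C(=C)CO[Si](C)(C)C(C)(C)C | intermediate
21 | (2R)-2-[(4R,5S)-5-[(3R,4R)-4-(TBS-oxy)-2-(TBS-oxymethyl)hexa-1,5-dien-3-yl]-2,2-dimethyl-1,3-dioxolan-4-yl]-3-oxobutan-2-yl 2-methylprop-2-enoate | CC(=O)[C@](C)(OC(=O)C(C)=C)[C@@H]1OC(C)(C)O[C@H]1[C@H]([C@H](O[Si](C)(C)C(C)(C)C)C=C)C(=C)CO[Si](C)(C)C(C)(C)C | intermediate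
22 | (4Z,6R,7R,8S,9R,10R) nine-membered lactone (O10, C3–C10) with C10 acetyl and methyl, C4 methyl, C6 OTBS, C7 3-(TBS-oxy)prop-1-en-2-yl, O8/O9 isopropylidene ketal | CC(=O)[C@]1(C)OC(=O)/C(C)=C\[C@@H](O[Si](C)(C)C(C)(C)C)[C@H](C(=C)CO[Si](C)(C)C(C)(C)C)[C@@H]2OC(C)(C)O[C@@H]12 | intermediate
23 | lithium C1,C2-enolate of 22 (not isolated) | [Li+].C=C([O-])[C@]1(C)OC(=O)/C(C)=C\[C@@H](O[Si](C)(C)C(C)(C)C)[C@H](C(=C)CO[Si](C)(C)C(C)(C)C)[C@@H]2OC(C)(C)O[C@@H]12 | intermediate
24 | (4Z,6R,7R,8S,9R,10R)-10-hydroxy-6-(TBS-oxy)-7-[3-(TBS-oxy)prop-1-en-2-yl]-8,9-(isopropylidenedioxy)-4,10-dimethylcyclodec-4-ene-1,3-dione, in equilibrium with its transannular hemiketal (not isolated) | C[C@]1(O)C(=O)CC(=O)/C(C)=C\[C@@H](O[Si](C)(C)C(C)(C)C)[C@H](C(=C)CO[Si](C)(C)C(C)(C)C)[C@@H]2OC(C)(C)O[C@@H]12 | intermediate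
25 | (4Z,6R,7R,8S,9R,10R)-6-(TBS-oxy)-7-[3-(TBS-oxy)prop-1-en-2-yl]-8,9-(isopropylidenedioxy)-4,10-dimethyl-3,10-epoxycyclodeca-2,4-dien-1-one | CC(C)(C)[Si](C)(C)O[C@@H]1/C=C(/C)C2=CC(=O)[C@](C)(O2)[C@@H]3OC(C)(C)O[C@H]3[C@H]1C(=C)CO[Si](C)(C)C(C)(C)C | intermediate
26 | (4Z,6R,7S,8S,9R,10R)-6-hydroxy-7-(3-hydroxyprop-1-en-2-yl)-8,9-(isopropylidenedioxy)-4,10-dimethyl-3,10-epoxycyclodeca-2,4-dien-1-one | O[C@@H]1/C=C(/C)C2=CC(=O)[C@](C)(O2)[C@@H]3OC(C)(C)O[C@H]3[C@H]1C(=C)CO | intermediate
27 | C12 lactol of 28, both C12 epimers (not isolated) | C=C1C(O)O[C@@H]2/C=C(/C)C3=CC(=O)[C@](C)(O3)[C@@H]4OC(C)(C)O[C@H]4[C@@H]12 | intermediate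
28 | (4Z,6R,7S,8S,9R,10R)-8,9-(isopropylidenedioxy)-1-oxo-3,10-epoxygermacra-2,4,11(13)-trien-12,6-olide | C=C1C(=O)O[C@@H]2/C=C(/C)C3=CC(=O)[C@](C)(O3)[C@@H]4OC(C)(C)O[C@H]4[C@@H]12 | intermediate
29 | (4Z,6R,7R,8S,9R,10R)-8,9-dihydroxy-1-oxo-3,10-epoxygermacra-2,4,11(13)-trien-12,6-olide | C=C1C(=O)O[C@@H]2/C=C(/C)C3=CC(=O)[C@](C)(O3)[C@H](O)[C@@H](O)[C@@H]12 | intermediate
30 | (4Z,6R,7S,8S,9R,10R)-9-hydroxy-8-(3-methylbutanoyloxy)-1-oxo-3,10-epoxygermacra-2,4,11(13)-trien-12,6-olide | C=C1C(=O)O[C@@H]2/C=C(/C)C3=CC(=O)[C@](C)(O3)[C@H](O)[C@@H](OC(=O)CC(C)C)[C@@H]12 | intermediate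
31 | (4Z,6R,7S,8S,9R,10R)-9-acetoxy-8-(3-methylbutanoyloxy)-1-oxo-3,10-epoxygermacra-2,4,11(13)-trien-12,6-olide | C=C1C(=O)O[C@@H]2/C=C(/C)C3=CC(=O)[C@](C)(O3)[C@H](OC(C)=O)[C@@H](OC(=O)CC(C)C)[C@@H]12 | target

## Step count and least certain steps

Total: 22 steps. Longest linear sequence: 22 steps (1 to 31); 5, 8 and 18 enter as single building blocks. Diol 2 is itself a catalogue compound, so starting there would save step 1.

Step 17 (key step). The enolate may fail to reach the lactone carbonyl if the nine-membered ring holds C3=O away from C2. In that case O-acyl transfer, an α-ketol shift of the C10 alkoxide or decomposition on warming would take over. Loss of silyl groups in the acid stage would be harmless, since step 18 removes them. The fallback reverses the order of the two ring-forming events. It sets out from 21, where the same base and acid treatment should give, without any ring strain, the open-chain 5-isopropenyl-3(2H)-furanone F1. Ring-closing metathesis between the isopropenyl group and the C5 vinyl group (same ruthenium catalyst, high dilution) then closes the ten-membered carbocycle directly and returns to the route at 25.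

Step 16. Ring closure may be too slow because of medium-ring strain and the low reactivity of the 1,1-disubstituted, electron-poor methacrylate. Dimerisation through the vinyl group, alkene migration or catalyst decay would then win. The fallback closes the ring on an unsubstituted acrylate and adds C15 afterwards. It sets out from 17: the alkoxide 19 is trapped with acryloyl chloride to give the enol ether acrylate F2 (not isolated), hydrolysed as in step 15 to the acrylate ketone F3. Metathesis gives the nine-membered (Z)-enoate lactone F4. α-Iodination (I2, pyridine, CH2Cl2) gives the α-iodo enoate F5, and Stille methylation (SnMe4, Pd2(dba)3, AsPh3, CuI) returns to the route at 22.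

Step 6. Face discrimination at C7 may be insufficient (addition to both faces of the allyl unit under the influence of C8), the syn preference may erode, and the aldehyde may polymerise in water. The fallback forms the C6–C7 bond by a metal-free allylboration with a tighter cyclic transition state. It sets out from 6: acetylation (Ac2O, DMAP) gives the acetate F6, and borylation with bis(pinacolato)diboron under Pd2(dba)3 catalysis gives the allylboronate F7 with the geometry of 7. Heating F7 with 8 in toluene and hydrolysing the borate returns to the route at 9.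

Step 8. Ring closure may occur with retention if the carboxyl group is activated instead of the hydroxyl, 10 may lactonise prematurely under acid during its isolation, or allylic transposition may intervene. The fallback inverts C6 intermolecularly at the ester stage. It sets out from 9: Mitsunobu esterification with 4-nitrobenzoic acid (PPh3, diisopropyl azodicarboxylate) gives the inverted 4-nitrobenzoate F8. Methanolysis (K2CO3, MeOH, 0 °C) frees the 6R alkoxide, which closes on the methyl ester and returns to the route at 11.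

Step 15. Face selectivity at C10 may be poor if a chelated transition state competes with the Felkin–Anh one, the basic vinyllithium may enolise the methyl ketone, or acylation of the hindered alkoxide may be incomplete. The fallback attaches the two carbon groups in the opposite order and uses chelation instead, which for that order leads to the same 10R centre. It sets out from 15: addition of CH2=C(OEt)Li gives the carbinol F9, and Dess–Martin oxidation gives the 1-ethoxyvinyl ketone F10. MeMgBr, after precomplexation with MgBr2·OEt2 in CH2Cl2, should add through the five-membered chelate with O9 to give the bromomagnesium alkoxide F11 (not isolated). Acylation of F11 with 18 gives 20, and the hydrolysis of step 15 returns to the route at 21.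

Step 21. Discrimination between the two secondary hydroxyls may be insufficient, leading to diacylation, the wrong mono-ester or acyl migration between O8 and O9. The fallback masks O8 with a silyl group, whose transfer responds more strongly to steric hindrance, and reverses the order of the acylations. It sets out from 29: Et3SiCl and imidazole give the 8-O-triethylsilyl ether F12, Ac2O/DMAP gives its 9-acetate F13, and HF·pyridine gives the 9-acetate 8-alcohol F14. Acylation of F14 with 3-methylbutanoic anhydride and DMAP returns to the route at 31.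

## Further compounds

F1 | step 17 | (2R)-2-[(4R,5S)-5-[(3R,4R)-4-(TBS-oxy)-2-(TBS-oxymethyl)hexa-1,5-dien-3-yl]-2,2-dimethyl-1,3-dioxolan-4-yl]-2-methyl-5-(prop-1-en-2-yl)furan-3(2H)-one | C=C(C)C1=CC(=O)[C@](C)(O1)[C@@H]2OC(C)(C)O[C@H]2[C@H]([C@H](O[Si](C)(C)C(C)(C)C)C=C)C(=C)CO[Si](C)(C)C(C)(C)C
F2 | step 16 | (2R)-3-ethoxy-2-[(4R,5S)-5-[(3R,4R)-4-(TBS-oxy)-2-(TBS-oxymethyl)hexa-1,5-dien-3-yl]-2,2-dimethyl-1,3-dioxolan-4-yl]but-3-en-2-yl prop-2-enoate | C=C(OCC)[C@](C)(OC(=O)C=C)[C@@H]1OC(C)(C)O[C@H]1[C@H]([C@H](O[Si](C)(C)C(C)(C)C)C=C)C(=C)CO[Si](C)(C)C(C)(C)C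
F3 | step 16 | (2R)-2-[(4R,5S)-5-[(3R,4R)-4-(TBS-oxy)-2-(TBS-oxymethyl)hexa-1,5-dien-3-yl]-2,2-dimethyl-1,3-dioxolan-4-yl]-3-oxobutan-2-yl prop-2-enoate | CC(=O)[C@](C)(OC(=O)C=C)[C@@H]1OC(C)(C)O[C@H]1[C@H]([C@H](O[Si](C)(C)C(C)(C)C)C=C)C(=C)CO[Si](C)(C)C(C)(C)C
F4 | step 16 | 4-demethyl analogue of 22 (nine-membered Z-enoate lactone without C15) | CC(=O)[C@]1(C)OC(=O)/C=C\[C@@H](O[Si](C)(C)C(C)(C)C)[C@H](C(=C)CO[Si](C)(C)C(C)(C)C)[C@@H]2OC(C)(C)O[C@@H]12
F5 | step 16 | 4-iodo analogue of 22 (iodine in place of the C15 methyl group) | CC(=O)[C@]1(C)OC(=O)/C(I)=C\[C@@H](O[Si](C)(C)C(C)(C)C)[C@H](C(=C)CO[Si](C)(C)C(C)(C)C)[C@@H]2OC(C)(C)O[C@@H]12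
F6 | step 6 | methyl 2-{acetoxy[(4S,5S)-5-{[(4-methoxybenzyl)oxy]methyl}-2,2-dimethyl-1,3-dioxolan-4-yl]methyl}prop-2-enoate | COc1ccc(COC[C@@H]2OC(C)(C)O[C@H]2C(OC(C)=O)C(=C)C(=O)OC)cc1
F7 | step 6 | methyl (2E)-3-[(4S,5S)-5-{[(4-methoxybenzyl)oxy]methyl}-2,2-dimethyl-1,3-dioxolan-4-yl]-2-[(4,4,5,5-tetramethyl-1,3,2-dioxaborolan-2-yl)methyl]prop-2-enoate | COc1ccc(COC[C@@H]2OC(C)(C)O[C@H]2/C=C(\CB3OC(C)(C)C(C)(C)O3)C(=O)OC)cc1
F8 | step 8 | methyl (3S,4R)-3-[(4S,5S)-5-{[(4-methoxybenzyl)oxy]methyl}-2,2-dimethyl-1,3-dioxolan-4-yl]-2-methylidene-4-[(4-nitrobenzoyl)oxy]hex-5-enoate | COc1ccc(COC[C@@H]2OC(C)(C)O[C@H]2[C@H]([C@H](OC(=O)c3ccc(cc3)[N+](=O)[O-])C=C)C(=C)C(=O)OC)cc1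
F9 | step 15 | 2-ethoxy-1-[(4S,5S)-5-[(3R,4R)-4-(TBS-oxy)-2-(TBS-oxymethyl)hexa-1,5-dien-3-yl]-2,2-dimethyl-1,3-dioxolan-4-yl]prop-2-en-1-ol (both C10 epimers) | C=C(OCC)C(O)[C@@H]1OC(C)(C)O[C@H]1[C@H]([C@H](O[Si](C)(C)C(C)(C)C)C=C)C(=C)CO[Si](C)(C)C(C)(C)C
F10 | step 15 | 2-ethoxy-1-[(4R,5S)-5-[(3R,4R)-4-(TBS-oxy)-2-(TBS-oxymethyl)hexa-1,5-dien-3-yl]-2,2-dimethyl-1,3-dioxolan-4-yl]prop-2-en-1-one | C=C(OCC)C(=O)[C@@H]1OC(C)(C)O[C@H]1[C@H]([C@H](O[Si](C)(C)C(C)(C)C)C=C)C(=C)CO[Si](C)(C)C(C)(C)C
F11 | step 15 | bromomagnesium (2R)-alkoxide corresponding to 19 | C=C(OCC)[C@](C)(O[Mg]Br)[C@@H]1OC(C)(C)O[C@H]1[C@H]([C@H](O[Si](C)(C)C(C)(C)C)C=C)C(=C)CO[Si](C)(C)C(C)(C)C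
F12 | step 21 | 8-O-triethylsilyl ether of 29 | C=C1C(=O)O[C@@H]2/C=C(/C)C3=CC(=O)[C@](C)(O3)[C@H](O)[C@@H](O[Si](CC)(CC)CC)[C@@H]12
F13 | step 21 | 9-O-acetyl-8-O-triethylsilyl derivative of 29 | C=C1C(=O)O[C@@H]2/C=C(/C)C3=CC(=O)[C@](C)(O3)[C@H](OC(C)=O)[C@@H](O[Si](CC)(CC)CC)[C@@H]12
F14 | step 21 | 9-O-acetyl derivative of 29 (free 8-hydroxyl) | C=C1C(=O)O[C@@H]2/C=C(/C)C3=CC(=O)[C@](C)(O3)[C@H](OC(C)=O)[C@@H](O)[C@@H]12
A1 | alternative 1 | benzoic acid | O=C(O)c1ccccc1
A2 | alternative 1 | (1S,2R)-1,2-dihydroxycyclohexa-3,5-diene-1-carboxylic acid | O[C@@H]1C=CC=C[C@@]1(O)C(=O)O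
A3 | alternative 2 | open-chain (Z)-C4 iodoalkene with terminal C1–C2 alkyne, C10 tertiary alcohol, both esters and the lactone in place | C#C[C@](C)(O)[C@H](OC(C)=O)[C@@H](OC(=O)CC(C)C)[C@@H]1[C@@H](/C=C(/C)I)OC(=O)C1=C
A4 | alternative 2 | ten-membered C3 ynone with the C10 hydroxyl on the alkyne terminus | C=C1C(=O)O[C@@H]2/C=C(/C)C(=O)C#C[C@](C)(O)[C@H](OC(C)=O)[C@@H](OC(=O)CC(C)C)[C@@H]12
A5 | alternative 3 | diene with a vinyl group on C10 of the furanone and a vinyl group on C7 of the lactone | C=C1C(=O)O[C@H](/C=C(/C)C2=CC(=O)[C@@](C)(C=C)O2)[C@H]1C=C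
A6 | alternative 3 | 8,9-didehydro bridged tricycle with an E C8=C9 alkene | C=C1C(=O)O[C@@H]2/C=C(/C)C3=CC(=O)[C@](C)(O3)/C=C/[C@@H]12
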